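**Retrosynthetic overview**
- Feature: in unit 2 (double-primed chromone), ring A (C4a''–C5''–C6''–C7''–C8''–C8a'' with O1'', 5''-OH and 7''-OH) is an intact phloroglucinol nucleus of threefold symmetry. C4''–C3''–C2'', with its aryl groups on C3'' and C2'', is an α-aryl aroylacetate.
- Key disconnection: C4''–C4a'' and O1''–C2'' are cut together. This gives unprotected phloroglucinol and an ethyl α-aryl-(4-benzyloxybenzoyl)acetate that already carries benzyl-protected unit 1.
- The ketoester is cut at C3''–C2'' (ester enolate plus 4-benzyloxybenzoyl chloride). The arylacetate is cut at C3'–C3'' (3'-bromoflavone plus Reformatsky reagent), so the ester enters only after the hydroxide-mediated chalcone step.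
- Unit 1 comes from mono-benzylated 2',6'-dihydroxy-4'-methoxyacetophenone and 4-benzyloxy-3-bromobenzaldehyde (chalcone, then I2/DMSO).
- Ring order: ring C of unit 1 (step 4), then ring C of unit 2 (step 8). All benzene rings are purchased, and the three benzyl ethers are removed last.

Key step: step 8

Assumption: the target has no stereocentre and its SMILES fixes no axial configuration, so the C3'–C3'' axis is treated as needing no control. Locants: unprimed = chromone of unit 1, primed = its 2-aryl ring, double-primed = chromone of unit 2, triple-primed = its 2-aryl ring.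

**Step 1**
Reactants: 1 2',6'-dihydroxy-4'-methoxyacetophenone
Product: 2 1-[2-(benzyloxy)-6-hydroxy-4-methoxyphenyl]ethanone
Conditions: BnBr (1.05 equiv), K2CO3 (1.1 equiv), acetone, reflux
Reagents that add atoms: benzyl bromide, BrCc1ccccc1
Why: Williamson etherification, in which the symmetrical bis-phenol should be alkylated only once because the remaining hydroxyl is locked in a hydrogen bond to the acetyl carbonyl and is far less nucleophilic.

**Step 2**
Reactants: 3 3-bromo-4-hydroxybenzaldehyde
Product: 4 4-(benzyloxy)-3-bromobenzaldehyde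
Conditions: BnBr (1.1 equiv), K2CO3, DMF, 50 °C
Reagents that add atoms: benzyl bromide, BrCc1ccccc1
Why: Williamson etherification of an acidic ortho-bromophenol under conditions to which the aldehyde and the aryl bromide are inert.

**Step 3**
Reactants: 2 1-[2-(benzyloxy)-6-hydroxy-4-methoxyphenyl]ethanone; 4 4-(benzyloxy)-3-bromobenzaldehyde
Product: 5 (E)-1-[2-(benzyloxy)-6-hydroxy-4-methoxyphenyl]-3-[4-(benzyloxy)-3-bromophenyl]prop-2-en-1-one
Conditions: KOH (aq, excess), EtOH, rt; then dilute HCl
Reagents that add atoms: none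
Why: Claisen–Schmidt condensation, in which aldehyde 4 has no α-hydrogen so only the methyl ketone of 2 can act as donor, and E1cB dehydration should give the conjugated E-enone as the thermodynamic geometry.

**Step 4**
Reactants: 5 (E)-1-[2-(benzyloxy)-6-hydroxy-4-methoxyphenyl]-3-[4-(benzyloxy)-3-bromophenyl]prop-2-en-1-one
Product: 7 5-(benzyloxy)-2-[4-(benzyloxy)-3-bromophenyl]-7-methoxy-4H-chromen-4-one, via flavanone 6 (not isolated)
Conditions: I2 (10 mol %), DMSO, 130 °C
Reagents that add atoms: none
Why: Iodine/DMSO oxidative cyclisation of a 2'-hydroxychalcone, in which 6-endo-trig oxa-Michael closure forms ring C of unit 1 as racemic flavanone 6, whose stereocentre is erased when α-iodination and loss of HI give the chromone while DMSO re-oxidises HI to I2.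

**Step 5**
Reactants: 7 5-(benzyloxy)-2-[4-(benzyloxy)-3-bromophenyl]-7-methoxy-4H-chromen-4-one; 8 ethyl bromoacetate
Product: 10 ethyl 2-[2-(benzyloxy)-5-(5-(benzyloxy)-7-methoxy-4-oxo-4H-chromen-2-yl)phenyl]acetate, via Reformatsky reagent 9 (not isolated)
Conditions: 8 (2.5 equiv), Zn dust (TMSCl-activated), THF, 40 °C; then 7, Pd2(dba)3 (2.5 mol %), XPhos (6 mol %), THF, 65 °C
Reagents that add atoms: none
Why: Negishi-type α-arylation of a Reformatsky reagent, in which the bulky biaryl phosphine lets zerovalent palladium insert into the ortho-alkoxy C–Br bond and the weakly basic zinc enolate should spare the vinylogous-ester carbonyl of the chromone.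

**Step 6**
Reactants: 11 4-(benzyloxy)benzoic acid
Product: 12 4-(benzyloxy)benzoyl chloride
Conditions: (COCl)2 (1.3 equiv), DMF (cat.), CH2Cl2, 0 °C to rt; concentrate and use crude
Reagents that add atoms: oxalyl chloride, ClC(=O)C(=O)Cl
Why: Vilsmeier-type activation of a carboxylic acid by oxalyl chloride/DMF, mild enough to leave the aryl benzyl ether untouched.

**Step 7**
Reactants: 10 ethyl 2-[2-(benzyloxy)-5-(5-(benzyloxy)-7-methoxy-4-oxo-4H-chromen-2-yl)phenyl]acetate; 12 4-(benzyloxy)benzoyl chloride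
Product: 14 ethyl 2-[2-(benzyloxy)-5-(5-(benzyloxy)-7-methoxy-4-oxo-4H-chromen-2-yl)phenyl]-3-[4-(benzyloxy)phenyl]-3-oxopropanoate (racemic), via lithium enolate 13 (not isolated)
Conditions: LiN(SiMe3)2 (2.2 equiv), THF, −78 °C; then 12 (1.1 equiv), −78 to −20 °C; aq NH4Cl
Reagents that add atoms: none
Why: Crossed Claisen-type C-acylation of an ester enolate, in which the benzylic CH2 is by far the most acidic site of 10, the acid chloride cannot enolise, the second equivalent of base stores the product as its stabilised enolate and so blocks double acylation, and the new α-stereocentre is racemic, labile through the enol and erased in step 8.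

**Step 8**
Reactants: 14 ethyl 2-[2-(benzyloxy)-5-(5-(benzyloxy)-7-methoxy-4-oxo-4H-chromen-2-yl)phenyl]-3-[4-(benzyloxy)phenyl]-3-oxopropanoate; 15 phloroglucinol (anhydrous)
Product: 18 5-(benzyloxy)-2-{4-(benzyloxy)-3-[2-(4-(benzyloxy)phenyl)-5,7-dihydroxy-4-oxo-4H-chromen-3-yl]phenyl}-7-methoxy-4H-chromen-4-one, via aroylketene 16 (not isolated), via hydroxyaryl diketone 17 (not isolated)
Conditions: 15 (3 equiv), Ph2O, 240–250 °C, no acid, N2 sweep with distillative removal of EtOH and H2O
Reagents that add atoms: none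
Why: Above about 200 °C the enol of 14 expels ethanol to give aroylketene 16, whose O-acylation of phloroglucinol is reversible at this temperature, whereas attack by a ring carbon followed by rearomatisation gives the chelated 2,4,6-trihydroxyphenyl diketone 17 and so fixes C4''–C4a''. A hydroxyl flanking the new acyl group then adds to the aroyl carbonyl in a 6-exo-trig closure (O1''–C2''), and the hemiketal loses water to give the 4-pyranone ring C of unit 2. The closest known reaction is the Mentzer thermal chromone synthesis, established for phloroglucinol with aroylacetates (flavones) and for α-substituted β-ketoesters (3-substituted chromones). No stereocentre is created, and the labile α-centre of 14 becomes the sp2 carbon C3''. The step needs chromone rather than Pechmann coumarin selectivity: without acid the ketone is not activated for attack by a ring carbon and is also shielded by the α-aryl group with its ortho-benzyloxy substituent, so the ketene carbon is the only strong electrophile, the former ester carbon ends on carbon and the ketone carbon ends on oxygen. Positional selectivity does not arise because all three CH and all three OH groups of 15 are equivalent, the excess of 15 suppresses a second annulation, and the gas sweep removes water before it can hydrolyse and decarboxylate 14.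

**Step 9**
Reactants: 18 5-(benzyloxy)-2-{4-(benzyloxy)-3-[2-(4-(benzyloxy)phenyl)-5,7-dihydroxy-4-oxo-4H-chromen-3-yl]phenyl}-7-methoxy-4H-chromen-4-one
Product: 19 5-hydroxy-2-{4-hydroxy-3-[5,7-dihydroxy-2-(4-hydroxyphenyl)-4-oxo-4H-chromen-3-yl]phenyl}-7-methoxy-4H-chromen-4-one (CNP0254254.0)
Conditions: H2 (1 atm), 10% Pd/C, THF–MeOH, rt
Reagents that add atoms: none
Why: Catalytic hydrogenolysis of three aryl benzyl ethers, under which the aryl-conjugated vinylogous-ester C2=C3 bonds of both chromones and the 7-methyl ether should stay intact at 1 atm and room temperature.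

**Compound list**
1 | 2',6'-dihydroxy-4'-methoxyacetophenone | CC(=O)c1c(O)cc(OC)cc1O | starting material
2 | 1-[2-(benzyloxy)-6-hydroxy-4-methoxyphenyl]ethanone | CC(=O)c1c(O)cc(OC)cc1OCc1ccccc1 | intermediate
3 | 3-bromo-4-hydroxybenzaldehyde | O=Cc1ccc(O)c(Br)c1 | starting material
4 | 4-(benzyloxy)-3-bromobenzaldehyde | O=Cc1ccc(OCc2ccccc2)c(Br)c1 | intermediate
5 | (E)-1-[2-(benzyloxy)-6-hydroxy-4-methoxyphenyl]-3-[4-(benzyloxy)-3-bromophenyl]prop-2-en-1-one | COc1cc(O)c(C(=O)/C=C/c2ccc(OCc3ccccc3)c(Br)c2)c(OCc2ccccc2)c1 | intermediate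
6 | 5-(benzyloxy)-2-[4-(benzyloxy)-3-bromophenyl]-7-methoxychroman-4-one (racemic flavanone, not isolated) | COc1cc(OCc2ccccc2)c2c(c1)OC(c1ccc(OCc3ccccc3)c(Br)c1)CC2=O | intermediate
7 | 5-(benzyloxy)-2-[4-(benzyloxy)-3-bromophenyl]-7-methoxy-4H-chromen-4-one | COc1cc(OCc2ccccc2)c2c(=O)cc(-c3ccc(OCc4ccccc4)c(Br)c3)oc2c1 | intermediate
8 | ethyl bromoacetate | CCOC(=O)CBr | starting material
9 | bromo(2-ethoxy-2-oxoethyl)zinc (Reformatsky reagent, not isolated) | CCOC(=O)C[Zn]Br | intermediate
10 | ethyl 2-[2-(benzyloxy)-5-(5-(benzyloxy)-7-methoxy-4-oxo-4H-chromen-2-yl)phenyl]acetate | CCOC(=O)Cc1cc(-c2cc(=O)c3c(OCc4ccccc4)cc(OC)cc3o2)ccc1OCc1ccccc1 | intermediate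
11 | 4-(benzyloxy)benzoic acid | OC(=O)c1ccc(OCc2ccccc2)cc1 | starting material
12 | 4-(benzyloxy)benzoyl chloride | ClC(=O)c1ccc(OCc2ccccc2)cc1 | intermediate
13 | lithium enolate of 10 (not isolated, geometry not defined) | [Li+].CCOC([O-])=Cc1cc(-c2cc(=O)c3c(OCc4ccccc4)cc(OC)cc3o2)ccc1OCc1ccccc1 | intermediate
14 | ethyl 2-[2-(benzyloxy)-5-(5-(benzyloxy)-7-methoxy-4-oxo-4H-chromen-2-yl)phenyl]-3-[4-(benzyloxy)phenyl]-3-oxopropanoate (racemic, labile α-centre) | CCOC(=O)C(C(=O)c1ccc(OCc2ccccc2)cc1)c1cc(-c2cc(=O)c3c(OCc4ccccc4)cc(OC)cc3o2)ccc1OCc1ccccc1 | intermediate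
15 | phloroglucinol | Oc1cc(O)cc(O)c1 | starting material
16 | 2-[2-(benzyloxy)-5-(5-(benzyloxy)-7-methoxy-4-oxo-4H-chromen-2-yl)phenyl]-3-[4-(benzyloxy)phenyl]-3-oxoprop-1-en-1-one (aroylketene, not isolated) | O=C=C(C(=O)c1ccc(OCc2ccccc2)cc1)c1cc(-c2cc(=O)c3c(OCc4ccccc4)cc(OC)cc3o2)ccc1OCc1ccccc1 | intermediate
17 | 2-[2-(benzyloxy)-5-(5-(benzyloxy)-7-methoxy-4-oxo-4H-chromen-2-yl)phenyl]-1-[4-(benzyloxy)phenyl]-3-(2,4,6-trihydroxyphenyl)propane-1,3-dione (not isolated) | O=C(c1c(O)cc(O)cc1O)C(C(=O)c1ccc(OCc2ccccc2)cc1)c1cc(-c2cc(=O)c3c(OCc4ccccc4)cc(OC)cc3o2)ccc1OCc1ccccc1 | intermediate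
18 | 5-(benzyloxy)-2-{4-(benzyloxy)-3-[2-(4-(benzyloxy)phenyl)-5,7-dihydroxy-4-oxo-4H-chromen-3-yl]phenyl}-7-methoxy-4H-chromen-4-one | COc1cc(OCc2ccccc2)c2c(=O)cc(-c3ccc(OCc4ccccc4)c(-c4c(-c5ccc(OCc6ccccc6)cc5)oc5cc(O)cc(O)c5c4=O)c3)oc2c1 | intermediate
19 | 5-hydroxy-2-{4-hydroxy-3-[5,7-dihydroxy-2-(4-hydroxyphenyl)-4-oxo-4H-chromen-3-yl]phenyl}-7-methoxy-4H-chromen-4-one (CNP0254254.0) | COc1cc(O)c2c(=O)cc(-c3ccc(O)c(-c4c(-c5ccc(O)cc5)oc5cc(O)cc(O)c5c4=O)c3)oc2c1 | target

**Totals**
Total step count: 9.
Longest linear sequence: 7 steps (1, 3, 4, 5, 7, 8, 9).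

**Steps most likely to fail**

1. Step 8.
   - Risks: hydrolysis and decarboxylation of the ketoester by the released water may outrun ketene formation. C-acylation at the crowded ketene carbon may be slow. Benzyl groups may migrate or be lost at 240 °C in the presence of a polyphenol.
   - Fallback: the annulation is given up and C3'–C3'' is formed instead by Suzuki–Miyaura coupling onto a preformed unit 2.
   - It sets out from 7. Miyaura borylation (B2pin2, Pd(dppf)Cl2, KOAc, dioxane, 90 °C) should give the pinacol boronate F1.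
   - Separately, commercial apigenin is perbenzylated (BnBr, K2CO3, DMF, 80 °C) to tri-O-benzylapigenin F2. This is lithiated at C3 with LiN(iPr)2 in THF at −78 °C and quenched with I2 to give the 3-iodoflavone F3.
   - Coupling of F1 with F3 (Pd(OAc)2, SPhos, K3PO4, toluene–water, 90 °C) should give the penta-O-benzyl biflavone F4.
   - Hydrogenolysis under the conditions of step 9 brings the sequence back to the route at 19.

2. Step 7.
   - Risks: O-acylation of the enolate, double acylation, or consumption of the acid chloride by the excess amide base.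
   - Fallback: acylation is replaced by aldol addition and oxidation.
   - It sets out from 10. Enolate 13 is generated with one equivalent of LiN(SiMe3)2 at −78 °C and treated with commercial 4-(benzyloxy)benzaldehyde to give the β-hydroxy ester F5. This is a diastereomer mixture, which does not matter because both centres are lost later.
   - Oxidation with Dess–Martin periodinane in CH2Cl2 at rt returns to the route at 14.

3. Step 5.
   - Risks: self-condensation or protonation of the zinc enolate on heating, its addition to the chromone carbonyl, and slow transmetalation next to the ortho-benzyloxy group.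
   - Fallback: the reactive zinc enolate is replaced by a soft, stabilised carbanion, and the surplus ester is removed afterwards.
   - It sets out from 7. Malonate arylation (diethyl malonate, Pd(OAc)2, P(tBu)3·HBF4, K3PO4, toluene, 100 °C) should give the diethyl arylmalonate F6.
   - Krapcho dealkoxycarbonylation (LiCl, DMSO–H2O, 150 °C) returns to the route at 10.

**Further compounds**
F1 | step 8 | 5-(benzyloxy)-2-[4-(benzyloxy)-3-(4,4,5,5-tetramethyl-1,3,2-dioxaborolan-2-yl)phenyl]-7-methoxy-4H-chromen-4-one | COc1cc(OCc2ccccc2)c2c(=O)cc(-c3ccc(OCc4ccccc4)c(B4OC(C)(C)C(C)(C)O4)c3)oc2c1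
F2 | step 8 | 5,7-bis(benzyloxy)-2-[4-(benzyloxy)phenyl]-4H-chromen-4-one | O=c1cc(-c2ccc(OCc3ccccc3)cc2)oc2cc(OCc3ccccc3)cc(OCc3ccccc3)c12
F3 | step 8 | 5,7-bis(benzyloxy)-2-[4-(benzyloxy)phenyl]-3-iodo-4H-chromen-4-one | O=c1c(I)c(-c2ccc(OCc3ccccc3)cc2)oc2cc(OCc3ccccc3)cc(OCc3ccccc3)c12
F4 | step 8 | 5-(benzyloxy)-2-{4-(benzyloxy)-3-[5,7-bis(benzyloxy)-2-(4-(benzyloxy)phenyl)-4-oxo-4H-chromen-3-yl]phenyl}-7-methoxy-4H-chromen-4-one | COc1cc(OCc2ccccc2)c2c(=O)cc(-c3ccc(OCc4ccccc4)c(-c4c(-c5ccc(OCc6ccccc6)cc5)oc5cc(OCc6ccccc6)cc(OCc6ccccc6)c5c4=O)c3)oc2c1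
F5 | step 7 | ethyl 2-[2-(benzyloxy)-5-(5-(benzyloxy)-7-methoxy-4-oxo-4H-chromen-2-yl)phenyl]-3-[4-(benzyloxy)phenyl]-3-hydroxypropanoate (racemic diastereomer mixture) | CCOC(=O)C(C(O)c1ccc(OCc2ccccc2)cc1)c1cc(-c2cc(=O)c3c(OCc4ccccc4)cc(OC)cc3o2)ccc1OCc1ccccc1
F6 | step 5 | diethyl 2-[2-(benzyloxy)-5-(5-(benzyloxy)-7-methoxy-4-oxo-4H-chromen-2-yl)phenyl]malonate | CCOC(=O)C(C(=O)OCC)c1cc(-c2cc(=O)c3c(OCc4ccccc4)cc(OC)cc3o2)ccc1OCc1ccccc1
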